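**Plan**

- Retrosynthesis: first the silyl ether and the ester C–O at C1′. The two chain termini (C1′–O and the CH2OH on C3′) are traced to the carbonyl and the O–CH2 of an (R)-β-alkyl-γ-butyrolactone, hence to a butenolide. Then the C1–C5′ bond between the quaternary decalin carbon and the chain CH2 is cut, giving a decalin C1 tertiary radical (from the tertiary alcohol via its caesium oxalate) and 4-ethenylfuran-2(5H)-one. Finally C1–CH3, C2–CH3, the C8–C8a ring bond and the C4a–alkenyl bond lead back to 3-methylcyclohexenone and 5-chloropentyne.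
- Forward: ring B is the purchased cyclohexenone. Alkenyl conjugate addition builds C4a, enolate alkylation closes ring A, and the exocyclic alkene is moved into the ring. The C2 methyl and the C1 methyl carbinol follow. The six-carbon chain is then joined in one step and adjusted (reduction, lactone opening/silylation, reduction, acylation, desilylation).
- Stereochemistry: C4a from the chiral Cu catalyst; C8a (trans fusion) and C2 (equatorial methyl) by equilibration α to the ketone; C1 by equatorial attack on the radical, anti to the axial C4a methyl; C3′ by ligand-controlled CuH reduction.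
- Enabling feature: decalin C1 is a fully alkyl-substituted ring carbon flanked by C2 and C8a and 1,3 to the axial C4a methyl, so its tertiary radical is easily formed, nucleophilic and face-biased. Chain atoms C5′, C4′, C3′, its CH2O branch, C2′ and C1′ map onto the vinyl CH2, vinyl CH, C4, C5, C3 and C2 of a 4-vinylbutenolide, an extended (1,6) radical acceptor.
- Locants: decalin as in the octahydronaphthalene names (C1 carries the chain, C2–CH3, C4a–CH3, C5=C6, C8a–H); chain C1′ (OCH2) to C5′ (CH2 on C1), C3′ the stereocentre.

Key step: step 8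

Remark on names: Dec = (1S,2R,4aR,8aR)-1,2,4a,5-tetramethyl-1,2,3,4,4a,7,8,8a-octahydronaphthalen-1-yl.

Assumption: the sense of induction of the Cu/phosphinamine catalyst (step 1) and of CuH/p-tol-BINAP (step 9) is taken from simple 3-methylcyclohexenone and β-alkyl butenolide substrates; the ligand antipode written is the one expected to give the R centre, and the other antipode is used if a model run shows the opposite sense.

Step 1
Reactants: 1 5-chloropent-1-yne; 2 3-methylcyclohex-2-en-1-one
Product: 4 (3R)-3-(5-chloropent-1-en-2-yl)-3-methylcyclohexan-1-one, via vinylalane 3 (not isolated)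
Conditions: DIBAL-H, Ni(dppp)Cl2 (3 mol %), THF, 0 → 23 °C; then 2, CuTC (10 mol %), (S,S)-SimplePhos-type phosphinamine ligand (11 mol %), Et2O, −30 °C; aq. HCl
Reagents that add atoms: none
Why: Ni-catalysed α-selective hydroalumination gives the internal vinylalane 3, whose alkenyl group is transferred in a Cu-catalysed asymmetric conjugate addition to the β-substituted enone, the chiral Cu complex choosing the enone face and so setting the quaternary centre (future C4a) as R, while the alkyl chloride is inert to both metals.

Step 2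
Reactants: 4 (3R)-3-(5-chloropent-1-en-2-yl)-3-methylcyclohexan-1-one
Product: 6 (4aR,8aS)-4a-methyl-5-methylideneoctahydronaphthalen-1(2H)-one, via cis-fused epimer 5 (not isolated)
Conditions: KOt-Bu (1.5 equiv), THF/t-BuOH, 0 → 40 °C
Reagents that add atoms: none
Why: Intramolecular C-alkylation of the enolate on the C2 side (6-exo-tet, methylenecyclohexane annulation; the other enolate could only give a bridged ring) closes ring A, and the excess alkoxide should then epimerise the enolisable ring-fusion carbon so that cis ketone 5 drains into the more stable trans-fused 6.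

Step 3
Reactants: 6 (4aR,8aS)-4a-methyl-5-methylideneoctahydronaphthalen-1(2H)-one
Product: 7 (4aR,8aS)-4a,5-dimethyl-3,4,4a,7,8,8a-hexahydronaphthalen-1(2H)-one
Conditions: RhCl3·3H2O (5 mol %), EtOH, 78 °C
Reagents that add atoms: none
Why: Rh–H addition/β-hydride elimination (metal-catalysed alkene isomerisation) should move the exocyclic 1,1-disubstituted alkene to the more stable trisubstituted C5=C6 position, beyond which it cannot travel because C4a is quaternary, and no free cation next to C4a is involved.

Step 4
Reactants: 7 (4aR,8aS)-4a,5-dimethyl-3,4,4a,7,8,8a-hexahydronaphthalen-1(2H)-one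
Product: 9 (2R,4aR,8aS)-2,4a,5-trimethyl-3,4,4a,7,8,8a-hexahydronaphthalen-1(2H)-one, via C2 epimer 8 (not isolated)
Conditions: LDA, THF, −78 °C; MeI, −78 → 0 °C; then NaOMe (cat.), MeOH, 23 °C
Reagents that add atoms: iodomethane CI
Why: Kinetic deprotonation should occur at the unhindered C2 methylene and not at the tertiary C8a–H, the enolate is C-methylated (enolate alkylation), and methoxide equilibration funnels the axial epimer 8 into the equatorial 2R methyl ketone while the trans fusion, already the thermodynamic one, stays.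

Step 5
Reactants: 9 (2R,4aR,8aS)-2,4a,5-trimethyl-3,4,4a,7,8,8a-hexahydronaphthalen-1(2H)-one
Product: 10 (1R,2R,4aR,8aS)-1,2,4a,5-tetramethyl-1,2,3,4,4a,7,8,8a-octahydronaphthalen-1-ol
Conditions: MeLi, anhydrous CeCl3, THF, −78 °C; aq. NH4Cl
Reagents that add atoms: methyllithium [Li]C
Why: The weakly basic organocerium reagent should add to the hindered, enolisable ketone without enolisation (1,2-addition), mainly from the equatorial face away from the axial C4a methyl, and the C1 configuration is of no consequence because it is erased in step 8.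

Step 6
Reactants: 10 (1R,2R,4aR,8aS)-1,2,4a,5-tetramethyl-1,2,3,4,4a,7,8,8a-octahydronaphthalen-1-ol
Product: 12 caesium 2-oxo-2-{[(1R,2R,4aR,8aS)-1,2,4a,5-tetramethyl-1,2,3,4,4a,7,8,8a-octahydronaphthalen-1-yl]oxy}acetate, via methyl oxalate 11 (not isolated)
Conditions: ClC(O)CO2Me, Et3N, DMAP (cat.), CH2Cl2, 0 → 23 °C; then CsOH·H2O (1.0 equiv), THF/H2O, 23 °C
Reagents that add atoms: methyl chlorooxoacetate COC(=O)C(=O)Cl; caesium hydroxide [Cs+].[OH-]
Why: The very electrophilic chlorooxoacetate acylates even a hindered tertiary alcohol under DMAP catalysis, and one equivalent of hydroxide hydrolyses the unhindered methyl ester in preference to the tertiary alkyl ester to give the stable caesium hemioxalate.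

Step 7
Reactants: 13 4-bromofuran-2(5H)-one
Product: 14 4-ethenylfuran-2(5H)-one
Conditions: Bu3SnCH=CH2, Pd(PPh3)4 (3 mol %), BHT (cat.), 1,4-dioxane, 80 °C
Reagents that add atoms: tributyl(vinyl)stannane C=C[Sn](CCCC)(CCCC)CCCC
Why: Stille coupling of the vinylogous acyl bromide under neutral conditions gives the diene lactone, with BHT and cold storage suppressing its polymerisation.

Step 8
Reactants: 12 caesium 2-oxo-2-{[(1R,2R,4aR,8aS)-1,2,4a,5-tetramethyl-1,2,3,4,4a,7,8,8a-octahydronaphthalen-1-yl]oxy}acetate; 14 4-ethenylfuran-2(5H)-one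
Product: 16 4-[2-(Dec)ethyl]furan-2(5H)-one, via deconjugated lactone 15 (not isolated)
Conditions: Ir[dF(CF3)ppy]2(dtbbpy)PF6 (1 mol %), H2O (10 equiv), DME/DMF 3:1, blue LEDs, 40–60 °C; then DBU (cat.), CH2Cl2, 23 °C
Reagents that add atoms: none
Why: The excited Ir(III) catalyst oxidises the carboxylate of 12 by single-electron transfer and the acyloxy radical loses two CO2 to leave the planar tertiary radical at decalin C1, which adds to the unsubstituted vinyl terminus of the electron-poor diene 14 (1,6-addition); the dienyl radical conjugated to the lactone carbonyl is reduced by Ir(II) to the dienolate, protonated by water, and DBU moves any β,γ-isomer 15 into conjugation. The closest known reaction type is the photoredox Giese-type coupling of tertiary-alcohol-derived caesium oxalates with electron-poor alkenes, in its vinylogous 1,6-variant with vinylbutenolides. No ring is closed. The one new stereocentre, quaternary C1, is under substrate control: the axial C4a methyl lies 1,3-syn-axial over the α-face of the radical, so the acceptor should bond on the equatorial β-face, placing the chain trans to the C4a methyl and cis to H-8a and leaving the C1 methyl axial, as in the target. The step needs site selectivity for the vinyl CH2 over the ring β-carbon and over the C5=C6 alkene, which polarity matching (nucleophilic radical, unhindered terminus of the electron-poor diene) and the inertness of an isolated trisubstituted alkene to a nucleophilic radical should secure. The C2, C4a and C8a centres are untouched, and the C1 configuration of 12 is irrelevant because the radical erases it.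

Step 9
Reactants: 16 4-[2-(Dec)ethyl]furan-2(5H)-one
Product: 17 (4R)-4-[2-(Dec)ethyl]oxolan-2-one
Conditions: Cu(OAc)2·H2O (5 mol %), (S)-p-tol-BINAP (5.5 mol %), (EtO)2MeSiH, t-BuOH, toluene, 0 → 23 °C
Reagents that add atoms: none
Why: Ligand-bound Cu–H adds hydride to the β-carbon of the butenolide and t-BuOH protonates the copper enolate (asymmetric CuH conjugate reduction of β-substituted butenolides), the chiral bisphosphine alone choosing the face of the remote C=C and setting C3′ as R, while the isolated trisubstituted alkene is not touched.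

Step 10
Reactants: 17 (4R)-4-[2-(Dec)ethyl]oxolan-2-one
Product: 19 (3R)-3-({[tert-butyl(dimethyl)silyl]oxy}methyl)-N-methoxy-N-methyl-5-(Dec)pentanamide, via hydroxy amide 18 (not isolated)
Conditions: MeNH(OMe)·HCl, AlMe3, CH2Cl2, 0 → 23 °C; Rochelle-salt work-up; crude 18, TBSCl, imidazole, DMF, 23 °C
Reagents that add atoms: N,O-dimethylhydroxylamine hydrochloride CNOC.Cl; tert-butyldimethylsilyl chloride CC(C)(C)[Si](C)(C)Cl
Why: The aluminium amide opens the γ-lactone by acyl substitution (Weinreb aminolysis), freeing only the former lactone oxygen as a primary alcohol that is silylated at once before it can relactonise, which fixes which chain terminus carries which oxygen function.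

Step 11
Reactants: 19 (3R)-3-({[tert-butyl(dimethyl)silyl]oxy}methyl)-N-methoxy-N-methyl-5-(Dec)pentanamide
Product: 21 (3R)-3-({[tert-butyl(dimethyl)silyl]oxy}methyl)-5-(Dec)pentan-1-ol, via aldehyde 20 (not isolated)
Conditions: DIBAL-H, THF, −78 °C; then MeOH, NaBH4, −78 → 0 °C
Reagents that add atoms: none
Why: DIBAL-H stops at the chelated tetrahedral intermediate of the Weinreb amide, methanol releases aldehyde 20 and borohydride reduces it in the same flask, the β-stereocentre not being enolisable and the silyl ether and alkene being inert.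

Step 12
Reactants: 21 (3R)-3-({[tert-butyl(dimethyl)silyl]oxy}methyl)-5-(Dec)pentan-1-ol; 22 icosanoic acid
Product: 23 (3R)-3-({[tert-butyl(dimethyl)silyl]oxy}methyl)-5-(Dec)pentyl icosanoate
Conditions: EDC·HCl, DMAP (cat.), CH2Cl2, 23 °C
Reagents that add atoms: none
Why: Carbodiimide/DMAP (Steglich) esterification of the single free primary alcohol with the fatty acid.

Step 13
Reactants: 23 (3R)-3-({[tert-butyl(dimethyl)silyl]oxy}methyl)-5-(Dec)pentyl icosanoate
Product: 24 (3R)-3-(hydroxymethyl)-5-(Dec)pentyl icosanoate (CNP0285344.1)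
Conditions: HF·pyridine, pyridine/THF, 0 → 23 °C
Reagents that add atoms: none
Why: Buffered fluoride cleaves the primary silyl ether under conditions that should neither hydrolyse the ester, promote acyl shift to the distant hydroxyl (a seven-membered orthoester would be needed) nor isomerise the trisubstituted alkene.

**Compound list**

1 | 5-chloropent-1-yne | ClCCCC#C | starting material
2 | 3-methylcyclohex-2-en-1-one | CC1=CC(=O)CCC1 | starting material
3 | (5-chloropent-1-en-2-yl)bis(2-methylpropyl)alumane | C=C(CCCCl)[Al](CC(C)C)CC(C)C | intermediate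
4 | (3R)-3-(5-chloropent-1-en-2-yl)-3-methylcyclohexan-1-one | O=C1CCC[C@@](C1)(C)C(=C)CCCCl | intermediate
5 | (4aR,8aR)-4a-methyl-5-methylideneoctahydronaphthalen-1(2H)-one (cis-fused) | O=C1CCC[C@@]2(C)C(=C)CCC[C@@H]12 | intermediate
6 | (4aR,8aS)-4a-methyl-5-methylideneoctahydronaphthalen-1(2H)-one (trans-fused) | O=C1CCC[C@@]2(C)C(=C)CCC[C@H]12 | intermediate
7 | (4aR,8aS)-4a,5-dimethyl-3,4,4a,7,8,8a-hexahydronaphthalen-1(2H)-one | O=C1CCC[C@@]2(C)C(C)=CCC[C@H]12 | intermediate
8 | (2S,4aR,8aS)-2,4a,5-trimethyl-3,4,4a,7,8,8a-hexahydronaphthalen-1(2H)-one (axial 2-methyl) | O=C1[C@@H](C)CC[C@@]2(C)C(C)=CCC[C@H]12 | intermediate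
9 | (2R,4aR,8aS)-2,4a,5-trimethyl-3,4,4a,7,8,8a-hexahydronaphthalen-1(2H)-one | O=C1[C@H](C)CC[C@@]2(C)C(C)=CCC[C@H]12 | intermediate
10 | (1R,2R,4aR,8aS)-1,2,4a,5-tetramethyl-1,2,3,4,4a,7,8,8a-octahydronaphthalen-1-ol | C[C@@]1(O)[C@H](C)CC[C@@]2(C)C(C)=CCC[C@H]12 | intermediate
11 | methyl (1R,2R,4aR,8aS)-1,2,4a,5-tetramethyl-1,2,3,4,4a,7,8,8a-octahydronaphthalen-1-yl oxalate | C[C@@]1(OC(=O)C(=O)OC)[C@H](C)CC[C@@]2(C)C(C)=CCC[C@H]12 | intermediate
12 | caesium 2-oxo-2-{[(1R,2R,4aR,8aS)-1,2,4a,5-tetramethyl-1,2,3,4,4a,7,8,8a-octahydronaphthalen-1-yl]oxy}acetate | C[C@@]1(OC(=O)C(=O)[O-])[C@H](C)CC[C@@]2(C)C(C)=CCC[C@H]12.[Cs+] | intermediate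
13 | 4-bromofuran-2(5H)-one | BrC1=CC(=O)OC1 | starting material
14 | 4-ethenylfuran-2(5H)-one | C=CC1=CC(=O)OC1 | intermediate
15 | 4-[2-(Dec)ethylidene]oxolan-2-one (E/Z mixture expected, E isomer drawn) | O=C1C/C(=C\C[C@@]2(C)[C@H](C)CC[C@@]3(C)C(C)=CCC[C@H]23)CO1 | intermediate
16 | 4-[2-(Dec)ethyl]furan-2(5H)-one | O=C1C=C(CC[C@@]2(C)[C@H](C)CC[C@@]3(C)C(C)=CCC[C@H]23)CO1 | intermediate
17 | (4R)-4-[2-(Dec)ethyl]oxolan-2-one | O=C1C[C@@H](CC[C@@]2(C)[C@H](C)CC[C@@]3(C)C(C)=CCC[C@H]23)CO1 | intermediate
18 | (3R)-3-(hydroxymethyl)-N-methoxy-N-methyl-5-(Dec)pentanamide | CON(C)C(=O)C[C@H](CO)CC[C@@]1(C)[C@H](C)CC[C@@]2(C)C(C)=CCC[C@H]12 | intermediate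
19 | (3R)-3-({[tert-butyl(dimethyl)silyl]oxy}methyl)-N-methoxy-N-methyl-5-(Dec)pentanamide | CON(C)C(=O)C[C@H](CO[Si](C)(C)C(C)(C)C)CC[C@@]1(C)[C@H](C)CC[C@@]2(C)C(C)=CCC[C@H]12 | intermediate
20 | (3R)-3-({[tert-butyl(dimethyl)silyl]oxy}methyl)-5-(Dec)pentanal | O=CC[C@H](CO[Si](C)(C)C(C)(C)C)CC[C@@]1(C)[C@H](C)CC[C@@]2(C)C(C)=CCC[C@H]12 | intermediate
21 | (3R)-3-({[tert-butyl(dimethyl)silyl]oxy}methyl)-5-(Dec)pentan-1-ol | OCC[C@H](CO[Si](C)(C)C(C)(C)C)CC[C@@]1(C)[C@H](C)CC[C@@]2(C)C(C)=CCC[C@H]12 | intermediate
22 | icosanoic acid | CCCCCCCCCCCCCCCCCCCC(=O)O | starting material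
23 | (3R)-3-({[tert-butyl(dimethyl)silyl]oxy}methyl)-5-(Dec)pentyl icosanoate | CCCCCCCCCCCCCCCCCCCC(=O)OCC[C@H](CO[Si](C)(C)C(C)(C)C)CC[C@@]1(C)[C@H](C)CC[C@@]2(C)C(C)=CCC[C@H]12 | intermediate
24 | (3R)-3-(hydroxymethyl)-5-[(1S,2R,4aR,8aR)-1,2,4a,5-tetramethyl-1,2,3,4,4a,7,8,8a-octahydronaphthalen-1-yl]pentyl icosanoate | CCCCCCCCCCCCCCCCCCCC(=O)OCC[C@H](CO)CC[C@@]1(C)[C@H](C)CC[C@@]2(C)C(C)=CCC[C@H]12 | target

**Step count and risks**

Total steps: 13. Longest linear sequence: 12 (steps 1–6, then 8–13); step 7 is a one-step branch.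

Steps most likely to fail:

1. Step 8. The electron-poor diene 14 may oligomerise through chain addition of adduct radicals, and the tertiary radical may be lost by reduction or disproportionation before it meets the acceptor; protonation of the dienolate may also give isomer mixtures that do not converge cleanly. The fallback sets out from 12 and comes back at 16, and builds the butenolide after the coupling instead of carrying it in the acceptor. Under the same photoredox conditions 12 is added 1,4 to methyl vinyl ketone to give 4-(Dec)butan-2-one F1. Kinetic enolisation at the methyl group (LDA, THF, −78 °C; the other α-position is hindered) and hydroxylation with 2-(phenylsulfonyl)-3-phenyloxaziridine give 1-hydroxy-4-(Dec)butan-2-one F2. (Triphenylphosphoranylidene)ketene in hot toluene (O-acylation, then intramolecular Wittig reaction) closes the butenolide 16.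

2. Step 1. Enantiofacial control may be insufficient, or transfer of the functionalised α-alkenyl group may be slow against isobutyl transfer or be disturbed by residual nickel. The fallback sets out from 1 (through alane 3) and comes back at 4, and reverses the roles so that the well-behaved methyl group is the nucleophile. Alane 3 is quenched with N-bromosuccinimide to give 2-bromo-5-chloropent-1-ene F3. Bromine–lithium exchange (t-BuLi, Et2O, −78 °C) and addition to 3-ethoxycyclohex-2-en-1-one give 1-(5-chloropent-1-en-2-yl)-3-ethoxycyclohex-2-en-1-ol F4. Aqueous acid converts this by Stork–Danheiser transposition into 3-(5-chloropent-1-en-2-yl)cyclohex-2-en-1-one F5. Cu/chiral NHC-catalysed 1,4-addition of MeMgBr (Et2O, 0 °C; 1,4 over 1,6 under NHC–Grignard control) then gives 4.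

3. Step 9. The chiral Cu–H may discriminate poorly between the two similar β-substituents (CH2O and CH2CH2R), or the catalyst may stall on the hindered substrate. The fallback sets out from 16 and comes back at 17, and replaces hydride conjugate addition by hydrogen addition on a carbonyl-chelated metal: Ru(OAc)2(BINAP)-catalysed hydrogenation of the butenolide under H2 pressure in MeOH, which leaves the unfunctionalised trisubstituted alkene alone. It makes no compound that the list lacks (none F0).

**Further compounds**

F1 | step 8 | 4-[(1S,2R,4aR,8aR)-1,2,4a,5-tetramethyl-1,2,3,4,4a,7,8,8a-octahydronaphthalen-1-yl]butan-2-one | CC(=O)CC[C@@]1(C)[C@H](C)CC[C@@]2(C)C(C)=CCC[C@H]12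
F2 | step 8 | 1-hydroxy-4-[(1S,2R,4aR,8aR)-1,2,4a,5-tetramethyl-1,2,3,4,4a,7,8,8a-octahydronaphthalen-1-yl]butan-2-one | OCC(=O)CC[C@@]1(C)[C@H](C)CC[C@@]2(C)C(C)=CCC[C@H]12
F3 | step 1 | 2-bromo-5-chloropent-1-ene | C=C(Br)CCCCl
F4 | step 1 | 1-(5-chloropent-1-en-2-yl)-3-ethoxycyclohex-2-en-1-ol | CCOC1=CC(O)(CCC1)C(=C)CCCCl
F5 | step 1 | 3-(5-chloropent-1-en-2-yl)cyclohex-2-en-1-one | O=C1C=C(CCC1)C(=C)CCCCl
F0 | step 9 | none | none
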